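**Retrosynthetic overview**

- The target is the threo (1R,2R) 8-O-4' neolignan. All four primary alcohols are unmasked at the end from esters in one hydride reduction (the C9 ester, the two malonate esters on the ring A oxygen, and the propanoate on ring B).
- Key disconnection: the C8–O(aryl) ether bond, made by carbene O–H insertion of the ring B phenol into a 2-diazo-3-oxo ester. Both stereocentres are then set in the same flask by transfer hydrogenation with dynamic kinetic resolution (syn, 2S,3R).
- The diazo keto ester comes from the ring A aldehyde and ethyl diazoacetate (aldol addition, then oxidation). The ring A aldehyde comes from vanillin by O-alkylation with diethyl chloromalonate, which is the glycerol-2-yl ether in masked form.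
- The ring B phenol comes from sinapic acid (esterification, then alkene hydrogenation).
- No ring is formed: ring A is bought in as vanillin and ring B as sinapic acid.

Assumption: catalysts, ligands, bases, solvents and simple reagents are bought; only the four carbon-contributing starting materials are numbered as such.

**Route**

Step 1
Reactants: 1 sinapic acid
Product: 3 methyl 3-(4-hydroxy-3,5-dimethoxyphenyl)propanoate, via methyl sinapate 2 (not isolated)
Conditions: MeOH, H2SO4 (cat.), reflux; then Pd/C (10 wt% Pd), H2 (1 atm), rt
Reagents that add atoms: methanol (CO)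
Why: Fischer esterification followed by palladium-catalysed hydrogenation of the conjugated C=C; both are routine, leave the hindered phenol and the aryl methyl ethers alone, and form no stereocentre.

Step 2
Reactants: 4 vanillin; 5 diethyl chloromalonate
Product: 6 diethyl 2-(4-formyl-2-methoxyphenoxy)propanedioate
Conditions: K2CO3 (1.5 equiv), acetone, reflux
Reagents that add atoms: none
Why: Williamson ether synthesis: the acidic phenol of vanillin is deprotonated by K2CO3 and displaces chloride from the doubly activated chloromalonate by SN2, installing the masked glycerol-2-yl ether; no stereocentre is formed.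

Step 3
Reactants: 6 diethyl 2-(4-formyl-2-methoxyphenoxy)propanedioate; 7 ethyl diazoacetate
Product: 9 ethyl 3-[4-(1,3-diethoxy-1,3-dioxopropan-2-yl)oxy-3-methoxyphenyl]-2-diazo-3-oxopropanoate, via racemic diazo carbinol 8 (not isolated)
Conditions: 7 (1.5 equiv), DBU (0.2 equiv), DMSO, rt; then IBX (2 equiv), rt
Reagents that add atoms: none
Why: DBU-catalysed aldol-type addition of ethyl diazoacetate to the aldehyde, then oxidation of the benzylic carbinol by 2-iodoxybenzoic acid in the same DMSO solution; the oxidation pulls the reversible aldol forward and removes the transient carbinol stereocentre.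

Step 4
Reactants: 9 ethyl 3-[4-(1,3-diethoxy-1,3-dioxopropan-2-yl)oxy-3-methoxyphenyl]-2-diazo-3-oxopropanoate; 3 methyl 3-(4-hydroxy-3,5-dimethoxyphenyl)propanoate
Product: 11 ethyl (2S,3R)-3-[4-(1,3-diethoxy-1,3-dioxopropan-2-yl)oxy-3-methoxyphenyl]-2-[2,6-dimethoxy-4-(3-methoxy-3-oxopropyl)phenoxy]-3-hydroxypropanoate, via racemic aryloxy keto ester 10 (not isolated)
Conditions: [RuCl2(p-cymene)]2 (2.5 mol%), 3 (1.3 equiv), ClCH2CH2Cl, 80 °C, slow addition of 9; then (S,S)-TsDPEN (6 mol%), HCO2H/Et3N (5:2), 35 °C
Reagents that add atoms: none
Why: Proposed new method: one divalent-ruthenium source does two jobs in one flask — first the chloride-bridged dimer is opened by the diazo carbon of 9, loses N2 and gives an electrophilic ruthenium carbene flanked by two carbonyls, the electron-rich phenol oxygen of 3 adds to it, and a 1,2-proton shift of the oxonium ylide (through the enol) releases racemic 10 with the C8–O bond in place; then added (S,S)-TsDPEN and Et3N turn the same metal into RuH[(S,S)-TsDPEN](p-cymene), which reduces the ketone by outer-sphere hydride and proton transfer while C2 of 10 epimerises fast through its enol, so all material funnels to one isomer: the CH–π contact between the cymene ligand and the ketone aryl ring fixes the ketone face (3R by the usual aryl-ketone model for the S,S ligand), and the C2 epimer that places its aryloxy group anti to the incoming hydride (Felkin–Anh) reacts fastest, giving the syn 2S,3R product; closest known reaction types are rhodium- or ruthenium-carbene O–H insertion of phenols into 2-diazo-1,3-dicarbonyl compounds and Noyori–Ikariya transfer hydrogenation of 2-alkoxy-3-oxo esters with dynamic kinetic resolution, and what is new is their merger on one metal, applied to a 2-aryloxy keto ester made in the flask.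

Step 5
Reactants: 11 ethyl (2S,3R)-3-[4-(1,3-diethoxy-1,3-dioxopropan-2-yl)oxy-3-methoxyphenyl]-2-[2,6-dimethoxy-4-(3-methoxy-3-oxopropyl)phenoxy]-3-hydroxypropanoate
Product: 12 (1R,2R)-1-[4-(1,3-dihydroxypropan-2-yl)oxy-3-methoxyphenyl]-2-[4-(3-hydroxypropyl)-2,6-dimethoxyphenoxy]propane-1,3-diol
Conditions: LiAlH4 (6 equiv), THF, 0 °C to rt; then H2O, 15% NaOH (aq)
Reagents that add atoms: none
Why: Lithium aluminium hydride reduction of all four esters to primary alcohols at once; neither stereocentre carries a group that hydride removes, and the activated 2-aryloxy ester is reduced at 0 °C faster than it enolises, so the threo arrangement is kept (the C2 label changes from S to R only because CH2OH ranks below the carbinol carbon).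

**Compound list**

1 | sinapic acid | COc1cc(/C=C/C(=O)O)cc(OC)c1O | starting material
2 | methyl sinapate (methyl (E)-3-(4-hydroxy-3,5-dimethoxyphenyl)prop-2-enoate) | COC(=O)/C=C/c1cc(OC)c(O)c(OC)c1 | intermediate
3 | methyl 3-(4-hydroxy-3,5-dimethoxyphenyl)propanoate | COC(=O)CCc1cc(OC)c(O)c(OC)c1 | intermediate
4 | vanillin | COc1cc(C=O)ccc1O | starting material
5 | diethyl chloromalonate | CCOC(=O)C(Cl)C(=O)OCC | starting material
6 | diethyl 2-(4-formyl-2-methoxyphenoxy)propanedioate | CCOC(=O)C(Oc1ccc(C=O)cc1OC)C(=O)OCC | intermediate
7 | ethyl diazoacetate | CCOC(=O)C=[N+]=[N-] | starting material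
8 | ethyl 3-[4-(1,3-diethoxy-1,3-dioxopropan-2-yl)oxy-3-methoxyphenyl]-2-diazo-3-hydroxypropanoate (racemic) | CCOC(=O)C(=[N+]=[N-])C(O)c1ccc(OC(C(=O)OCC)C(=O)OCC)c(OC)c1 | intermediate
9 | ethyl 3-[4-(1,3-diethoxy-1,3-dioxopropan-2-yl)oxy-3-methoxyphenyl]-2-diazo-3-oxopropanoate | CCOC(=O)C(=[N+]=[N-])C(=O)c1ccc(OC(C(=O)OCC)C(=O)OCC)c(OC)c1 | intermediate
10 | ethyl 3-[4-(1,3-diethoxy-1,3-dioxopropan-2-yl)oxy-3-methoxyphenyl]-2-[2,6-dimethoxy-4-(3-methoxy-3-oxopropyl)phenoxy]-3-oxopropanoate (racemic) | CCOC(=O)C(Oc1c(OC)cc(CCC(=O)OC)cc1OC)C(=O)c1ccc(OC(C(=O)OCC)C(=O)OCC)c(OC)c1 | intermediate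
11 | ethyl (2S,3R)-3-[4-(1,3-diethoxy-1,3-dioxopropan-2-yl)oxy-3-methoxyphenyl]-2-[2,6-dimethoxy-4-(3-methoxy-3-oxopropyl)phenoxy]-3-hydroxypropanoate | COc1cc([C@@H](O)[C@@H](C(=O)OCC)Oc2c(OC)cc(CCC(=O)OC)cc2OC)ccc1OC(C(=O)OCC)C(=O)OCC | intermediate
12 | (1R,2R)-1-[4-(1,3-dihydroxypropan-2-yl)oxy-3-methoxyphenyl]-2-[4-(3-hydroxypropyl)-2,6-dimethoxyphenoxy]propane-1,3-diol | COc1cc([C@@H](O)[C@@H](CO)Oc2c(OC)cc(CCCO)cc2OC)ccc1OC(CO)CO | target

**Step count**

Total steps: 5. Longest linear sequence: 4 (steps 2, 3, 4 and 5 from vanillin); step 1 is the side branch that supplies the ring B phenol.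

**Steps most likely to fail, and fallbacks**

Step 4 (the proposed new step). Three things can go wrong:
- The chloride dimer may transfer the doubly acceptor-substituted carbene sluggishly.
- The ruthenium left after the insertion stage may not ligate cleanly to TsDPEN.
- The syn preference has to hold for a hindered 2-aryloxy group.

The fallback uses known chemistry and splits the step into two separately catalysed reactions. It sets out from 9 (with 3). Rh2(OAc)4 (1 mol%) in CH2Cl2 at 40 °C performs the phenol O–H insertion, and the racemic keto ester 10 is isolated. Preformed RuCl[(S,S)-TsDPEN](p-cymene) (2 mol%) with HCO2H/Et3N (5:2) in CH2Cl2 at 30 °C then carries out the transfer hydrogenation with dynamic kinetic resolution. The fallback comes back to the route at 11 and makes no compound outside the list (none, F0).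

Step 5. LiAlH4 can deprotonate the aryloxymalonate C–H, parking it as an enolate that resists reduction or fragments. It can also enolise C2 of the hydroxy ester, giving erythro material or retro-aldol products. The fallback sets out from 11 and replaces the single aluminium hydride step by a chemoselective two-stage borohydride sequence. NaBH4 in THF/MeOH (0 °C to rt) is a protic medium in which the malonate is never held as an enolate. It reduces the three activated ethyl esters and leaves the unactivated propanoate, giving methyl 3-[4-[(1R,2R)-1-[4-(1,3-dihydroxypropan-2-yl)oxy-3-methoxyphenyl]-1,3-dihydroxypropan-2-yl]oxy-3,5-dimethoxyphenyl]propanoate F1. LiBH4 in THF (rt to 50 °C) then reduces the remaining methyl ester, and the fallback comes back at 12.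

Step 3. The aldehyde is electron-rich, so the aldol equilibrium with ethyl diazoacetate may lie on the wrong side. The acidic malonate C–H can also consume DBU, and IBX may oxidise elsewhere. The fallback sets out from 6 (with 7) and swaps aldol/oxidation for homologation/diazo transfer. Roskamp reaction with SnCl2 (10 mol%) in CH2Cl2 at rt inserts the diazoacetate carbon into the aldehyde C–H bond and gives ethyl 3-[4-(1,3-diethoxy-1,3-dioxopropan-2-yl)oxy-3-methoxyphenyl]-3-oxopropanoate F2. Regitz diazo transfer with 4-acetamidobenzenesulfonyl azide and Et3N in MeCN then gives the diazo keto ester, and the fallback comes back at 9.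

**Further compounds**

F0 | step 4 | none | none
F1 | step 5 | methyl 3-[4-[(1R,2R)-1-[4-(1,3-dihydroxypropan-2-yl)oxy-3-methoxyphenyl]-1,3-dihydroxypropan-2-yl]oxy-3,5-dimethoxyphenyl]propanoate | COc1cc([C@@H](O)[C@@H](CO)Oc2c(OC)cc(CCC(=O)OC)cc2OC)ccc1OC(CO)CO
F2 | step 3 | ethyl 3-[4-(1,3-diethoxy-1,3-dioxopropan-2-yl)oxy-3-methoxyphenyl]-3-oxopropanoate | CCOC(=O)CC(=O)c1ccc(OC(C(=O)OCC)C(=O)OCC)c(OC)c1
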